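**Remarks on conventions and assumptions.** (i) Locants C1–C15 and O6, O8, O9 are those of the target and are used for every intermediate; β is the face of the six-membered ring that carries C14, α the other face. (ii) Assumption: the epimers at the acetal carbon C15 (compounds 7–17) and at the carbinol C1 (compound 10) are carried on unseparated, because both centres are erased later; these atoms carry no descriptor in the SMILES.

## Analysis of the target

The target is an elemane-type sesquiterpenoid: one cyclohexane ring whose six carbons C5–C10 are all stereogenic, with a trans-fused α-methylene-γ-butyrolactone (C7–C11(=C13)–C12(=O)–O8–C8) as the only other ring. C10 is quaternary and carries the C14 methyl (β) and the C1=C2 vinyl group (α). C9 bears an acetate (α), C6 an angelate (β) and C5 the 2-substituted acrolein C4(=C3)–C15HO (β). In the chair that keeps the lactone diequatorial (C11 β, O8 α), C4 and the vinyl group are equatorial and C14, O6 and O9 are axial, so O6 is cis to both neighbours C4 and C11, and O9 is cis to O8. Three labile units must survive to the end: the methylene lactone and the enal (both Michael acceptors) and the Z-angelate, which isomerises to the tiglate with nucleophiles or base; a free O6–H would also close onto C15 as a lactol or pull the lactone acyl group over from O8. The difficulty lies in six contiguous centres including the vinyl-bearing quaternary carbon, in telling O6, O8 and O9 apart, and in the order in which the acceptors are unveiled. The plan rests on two features: the ring with C14 on C10, a carbonyl-ready C9 and the three-carbon branch C11–C13 on C7 is the p-menthane skeleton of carvone, and O6 sits cis to C4 on the neighbouring carbon, so an O6-bound two-carbon acetal (C15–C4) can deliver C4 to C5 intramolecularly.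

## Retrosynthetic reasoning

**C3–C4 (23 ⇒ 22).** The exocyclic methylene of the acrolein is removed first. The enal is the most electrophilic group and should exist for one step only. Once O6 is acylated no lactol can form, and C4 is the only enolisable aldehyde α-carbon, so a mild α-methylenation is all that the forward step requires.

**O6–acyl bond and the aldehyde mask (22 ⇒ 21 ⇒ 18 + 19).** The angelate is cut next, because its Z-alkene should see as few steps as possible. Acylating O6 demands that C15 be held in an open-chain masked form; with a free aldehyde, O6 and C15 would close to a lactol and the anomeric oxygen would be acylated instead. The dithiane of 21 and 18 does this and is removed without acid or base.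

**C15–S bonds (18 ⇒ 17).** The dithiane is traced back to the cyclic mixed acetal of 17, in which C15 is bonded to O6. This acetal is what remains of the tether used in the key step, and it protects O6 and C15 in one unit through all the oxidations on the other side of the ring.

**O9–acetyl, O8–C12 and the C12 oxidation level (17 ⇒ 16 ⇒ 14 ⇒ 13).** The acetate is removed, then the lactone C–O bond, then the C12 oxygen, which leads to the isopropenyl group of 13 as a latent α-methylene lactone. Cutting here needs no protecting group on the diol: O6 is locked in the acetal and the axial O9 cannot reach the equatorial C11 branch, so O8 is the only oxygen that can close onto C12, and after that O9 is the only free hydroxyl.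

**C9–H and C8–O (13 ⇒ 12 ⇒ 11).** The cis-diol is taken back to the C9 ketone: hydride adds to C9, and O8 enters through the enolate, which can only form towards C8 because C10 is quaternary. The carbonyl of 1 thus serves as enone acceptor, as the enolate that forms C10–C1, as the enolate that brings in O8, and finally as the C9 stereocentre.

**C1=C2 (11 ⇒ 10).** The vinyl group is traced to a 1-hydroxyethyl group. C10 has no hydrogen, so dehydration can run only towards C2, and the carbinol configuration is irrelevant.

**C4–C5 and C10–C1 (10 ⇒ 7 + 8, through 9).** This is the central disconnection. Both bonds at the ends of the enone of 7 are cut in one operation: the radical at C4, held on O6, closes onto C5, and the enolate 9 that results takes up 8 at C10. One ring, two skeletal bonds and the centres C5 and C10 come from this step, and the ring-fusion constraint rather than a reagent sets the relative configuration.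

**C6–O and the tether (7 ⇒ 5 + 6; 5 ⇒ 4 ⇒ 3 ⇒ 2 ⇒ 1).** The iodoacetal is cut at O6 into 5 and 6. The cis alcohol 5 comes from its trans epimer 3 by inversion via 4, because γ-oxygenation of the linear dienol ether 2 should occur anti to the C7 substituent. Compound 2 is the thermodynamic enol derivative of 1, which already holds the ring, C14, C7 with its configuration and C11–C13.

## Alternatives that were turned down

**Alternative 1:** The ring is opened at C9–C10 to the acyclic C9 aldehyde A1, in which C10 is the γ-carbon of an (E)-allylsilane and C5–C8 already bear their substituents. In the forward step a Lewis acid such as BF3·OEt2 activates the aldehyde, and intramolecular Hosomi–Sakurai attack through C10 closes the cyclohexane, creates the quaternary carbon and the C9 carbinol, and releases the vinyl group, giving A2. In its favour, one step makes the ring, the hardest carbon and the vinyl group without any dehydration, and C12, C15 and O6 are already near their final state, so the endgame after A2 is short. Against it, A1 carries four contiguous stereocentres on an open chain, each needing its own asymmetric bond formation and orthogonal protection, with an angelate and two acrylate units exposed from early on. The cyclisation must also set C9 (axial oxygen, cis to O8) and C10 through a chair transition state that has O6 axial and competes with chelation of the α-silyloxy aldehyde. On convergency and on direct formation of the vinyl group this plan is stronger. The chosen route instead takes the ring, C14, C7 and C11–C13 from 1, reaches 7 in five steps and fixes C5 and C10 by ring fusion.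

**Alternative 2:** The ring is opened at C5–C6, with C15 at the acid level, to the C6 aldehyde A3 carrying a 2-(bromomethyl)enoate. Zinc metal inserts into the allylic bromide, the allylzinc adds through its γ-carbon C5 to the aldehyde (Barbier-type closure), and the alkoxide lactonises onto the C15 ester to give the cis-fused methylene lactone A4. This reaction type is dependable and tolerant; in one step it closes the ring, sets C5 and C6 and installs the C4=C3 methylene, and here it is stronger than the chosen route, which needs a separate methylenation. Against it, the all-carbon quaternary centre C10 must be made beforehand on an acyclic chain, and the C5/C6 configuration relative to C7 and C10 depends on a cyclic allylzinc transition state next to that quaternary carbon. After A4 the temporary lactone has to be reduced back to the aldehyde level while a second, nearly identical methylene lactone is built at O8 and O8 is told apart from O9 after acetonide removal. That is a long redox and protecting-group tail. The chosen route keeps C15 at the aldehyde level as an acetal throughout and avoids two similar acceptors at the same time.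

**Alternative 3:** The lactone is cut at C7–C11 to the O8 diazophosphonoacetate A5, a cyclohexane with C7H2. Dirhodium tetraacetate Rh2(OAc)4 generates the carbenoid, 1,5-insertion into the equatorial C7–H bond gives the trans-fused phosphono lactone A6, and a Horner–Wadsworth–Emmons reaction then introduces the methylene. In its favour, C7 and the lactone ring arise in one late step with retention, and the methylene lactone is never carried through other chemistry, which is a real advantage over the chosen route. Against it, the carbenoid meets three alkenes (C1=C2, C4=C3, the angelate) open to cyclopropanation and a competing C9–H bond, and the wanted C7–H bond is inductively deactivated by the neighbouring C6 acyloxy group. A5 further needs C5, C6, C8, C9 and C10 assembled on a ring that lacks the C7 branch, so no terpene maps onto it and the ring must be built from scratch. The chosen route has C7 and C11–C13 in place from the first step and makes the lactone from carbons already present.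

Key step: step 6

## Route

Step 1
Reactants: 1 (S)-(+)-carvone
Product: 2 linear trimethylsilyl dienol ether of 1 [(5R)-2-methyl-5-(prop-1-en-2-yl)-1-(trimethylsilyloxy)cyclohexa-1,3-diene; C9–OSiMe3 with C9=C10 and C5=C6]
Conditions: MeMgBr, FeCl3 (cat.), Et2O, −20 °C; then Me3SiCl, Et3N, DMPU, −20 °C → rt
Reagents that add atoms: chlorotrimethylsilane, C[Si](C)(C)Cl
Why: Iron-modified methylmagnesium bromide (Kharasch-type reagent) acts as a base rather than a nucleophile and gives the thermodynamic, linearly conjugated dienolate by γ-deprotonation at C6, which is silylated on oxygen; C7 is not touched.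

Step 2
Reactants: 2 linear trimethylsilyl dienol ether
Product: 3 trans γ-hydroxy enone [(4R,5S)-4-hydroxy-2-methyl-5-(prop-1-en-2-yl)cyclohex-2-en-1-one; 6α-OH, trans to the C7 isopropenyl group]
Conditions: mCPBA, NaHCO3, CH2Cl2, −20 °C; then 1 M HCl, THF, 0 °C
Reagents that add atoms: 3-chloroperoxybenzoic acid, O=C(OO)c1cccc(Cl)c1
Why: Vinylogous Rubottom oxidation: the peracid should epoxidise the distal C5=C6 bond of the electron-rich diene on the face opposite the C7 substituent, and silyloxy-assisted opening gives the enone with O6 on the α face. The isolated isopropenyl alkene is far less nucleophilic.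

Step 3
Reactants: 3 trans γ-hydroxy enone
Product: 4 cis 4-nitrobenzoate [4-nitrobenzoate of the 6β alcohol; (4S,5S) in carvone locants]
Conditions: 4-O2NC6H4CO2H, PPh3, DIAD, toluene, 0 °C → rt
Reagents that add atoms: 4-nitrobenzoic acid, OC(=O)c1ccc(cc1)[N+](=O)[O-]
Why: Mitsunobu reaction with SN2 inversion at the allylic C6; 4-nitrobenzoic acid is the acid of choice for alcohols flanked by a branch. The activated oxygen is syn to H7, so anti elimination towards C7 is not available.

Step 4
Reactants: 4 cis 4-nitrobenzoate
Product: 5 cis γ-hydroxy enone [(4S,5S)-4-hydroxy-2-methyl-5-(prop-1-en-2-yl)cyclohex-2-en-1-one; 6β-OH, cis to the C7 isopropenyl group]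
Conditions: K2CO3 (cat.), MeOH, 0 °C
Reagents that add atoms: none
Why: Transesterification of the activated aryl ester; catalytic base, low temperature and short contact keep the γ-hydroxy enone from enolising.

Step 5
Reactants: 5 cis γ-hydroxy enone; 6 ethyl vinyl ether
Product: 7 iodoacetal [(4S,5S)-4-(1-ethoxy-2-iodoethoxy)-2-methyl-5-(prop-1-en-2-yl)cyclohex-2-en-1-one; O6–C15H(OEt)–C4H2I, both C15 epimers]
Conditions: N-iodosuccinimide, CH2Cl2, −40 → 0 °C
Reagents that add atoms: N-iodosuccinimide, O=C1CCC(=O)N1I
Why: Iodoacetalisation: the iodonium ion of the enol ether is opened by O6–H at the oxocarbenium carbon. The enol ether is far more reactive towards the iodine source than the isopropenyl group, and the new acetal centre is inconsequential.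

Step 6
Reactants: 7 iodoacetal; 8 acetaldehyde
Product: 10 aldol adduct [cis-fused bicyclic acetal ketone: C9 ketone; 10β-methyl; 10α-(1-hydroxyethyl); 7β-isopropenyl; 5β,6β-fused 15-ethoxytetrahydrofuran O6–C15–C4–C5], via diethylboron enolate 9 (not isolated)
Conditions: Et3B (3 equiv), 8 (8 equiv), dry air (slow addition), CH2Cl2, −78 → −40 °C; then MeOH, pH 7 buffer
Reagents that add atoms: none
Why: Ethyl radicals from Et3B and oxygen abstract iodine from 7, and the primary C4 radical adds to C5, the β-carbon of the enone, in a 5-exo-trig closure that forms the tetrahydrofuran ring O6–C15–C4–C5–C6 (Ueno–Stork haloacetal cyclisation). The tertiary α-keto radical at C10 is then captured by Et3B in a homolytic substitution at boron, which gives the regiodefined enolate 9 and releases the ethyl radical that carries the chain. Enolate 9 adds to 8 through a closed six-membered (Zimmerman–Traxler) transition state and so forms C10–C1 and the quaternary carbon; the closest known reaction type is the Et3B-mediated radical conjugate addition–aldol sequence (radical-polar crossover), here with a tetrasubstituted enolate carbon as the less-tested element. C5 is controlled by C6: the two-atom tether can reach C5 only on the face of O6, so the new five-membered ring is necessarily cis-fused and C4 ends up β. C10 is controlled by C5: allylic 1,2-strain with the C14 methyl pushes the C5–C4 bond pseudoaxial on the β face, where the 6β oxygen also sits, so the aldehyde should be taken up on the α face and C14 stays β. The configurations at C1 and C15 are of no consequence. The step needs the radical to choose the enone over the isopropenyl alkene, which the 5-exo geometry and the polarity match of a nucleophilic alkyl radical with an electron-poor alkene secure, and it needs aldol capture to outrun protonation of 9, which excess 8, dry conditions and low temperature serve.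

Step 7
Reactants: 10 aldol adduct
Product: 11 vinyl ketone [as 10, with 10α-vinyl (C1=C2) in place of the 1-hydroxyethyl group]
Conditions: Burgess reagent (methyl N-(triethylammoniosulfonyl)carbamate), toluene, 70 °C
Reagents that add atoms: none
Why: Burgess dehydration (syn elimination through the sulfamate ester): C10 has no hydrogen, so only the C2 methyl can supply the proton and both carbinol epimers give the vinyl group. Neutral conditions avoid retro-aldol cleavage of the β-hydroxy ketone.

Step 8
Reactants: 11 vinyl ketone
Product: 12 8α-hydroxy ketone [as 11, with equatorial 8α-OH, trans to the C7 isopropenyl group]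
Conditions: KN(SiMe3)2, THF, −78 °C; then 2-(phenylsulfonyl)-3-phenyloxaziridine, −78 °C; sat. NH4Cl
Reagents that add atoms: 2-(phenylsulfonyl)-3-phenyloxaziridine (Davis oxaziridine), O=S(=O)(c1ccccc1)N1OC1c1ccccc1
Why: Davis hydroxylation of the potassium enolate, which can form only towards C8. The oxidant should approach the α face, anti to the adjacent C7 substituent and away from the axial 10β-methyl and 6β-oxygen, to give the equatorial 8α-alcohol; the alkenes are not oxidised.

Step 9
Reactants: 12 8α-hydroxy ketone
Product: 13 8α,9α-diol [as 12, with axial 9α-OH, cis to O8]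
Conditions: LiBH(s-Bu)3, THF, −78 °C; then NaOH, H2O2, 0 °C
Reagents that add atoms: none
Why: The bulky trialkylborohydride should attack the chair cyclohexanone along the equatorial trajectory on the β face, avoiding the axial hydrogens at C5 and C7, and so give the axial 9α-alcohol. This is the usual outcome for 2-alkoxy- and 2,2-disubstituted cyclohexanones with this reagent.

Step 10
Reactants: 13 8α,9α-diol
Product: 14 8α,9α,12-triol [as 13, with C7 bearing C11(=C13H2)–C12H2OH]
Conditions: SeO2 (0.5 equiv), t-BuOOH (decane), CH2Cl2, rt
Reagents that add atoms: selenium dioxide (oxygen-transfer agent), O=[Se]=O; tert-butyl hydroperoxide (terminal oxidant), CC(C)(C)OO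
Why: SeO2 allylic oxidation (ene reaction, then 2,3-sigmatropic shift): the isopropenyl group is the only alkene with allylic hydrogens, since the C10 vinyl group has none, and its methyl reacts in preference to the C7 methine. Any material oxidised further to the aldehyde converges in step 11.

Step 11
Reactants: 14 8α,9α,12-triol
Product: 16 9α-hydroxy 8α,12-lactone [trans-fused α-methylene-γ-butyrolactone C7–C11(=C13)–C12(=O)–O8; 9α-OH free; acetal intact], via 8,12-lactol 15 (not isolated)
Conditions: MnO2 (activated, excess), CH2Cl2, rt
Reagents that add atoms: none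
Why: MnO2 oxidises the allylic alcohol to the 2-substituted acrolein, which the neighbouring equatorial O8–H traps as lactol 15; this allylic lactol is oxidised on to the lactone. O9 cannot reach C12 and O6 is held in the acetal, so only the 8,12-lactone can form, and the saturated 9-OH is inert to MnO2.

Step 12
Reactants: 16 9α-hydroxy 8α,12-lactone
Product: 17 9α-acetate [as 16, with 9α-OAc]
Conditions: Ac2O, Et3N, DMAP (cat.), CH2Cl2, rt
Reagents that add atoms: acetic anhydride, CC(=O)OC(C)=O
Why: DMAP-catalysed acetylation of the only free hydroxyl, the axial neopentyl 9α-OH.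

Step 13
Reactants: 17 9α-acetate
Product: 18 6β-hydroxy dithiane [tetrahydrofuran opened: free axial 6β-OH; C5 bears C4H2–C15H(1,3-dithian-2-yl)]
Conditions: HS(CH2)3SH, BF3·OEt2, CH2Cl2, −40 → 0 °C
Reagents that add atoms: propane-1,3-dithiol, SCCCS
Why: Lewis acid-mediated transthioacetalisation: ionisation of the mixed acetal gives an oxocarbenium ion, and the monothioacetal then opens with loss of O6 to a thionium ion that closes the dithiane. O6–H is freed while C15 stays masked at the aldehyde level, and both acetal epimers converge. Without base the thiol should not add to the methylene lactone at low temperature.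

Step 14
Reactants: 18 6β-hydroxy dithiane; 19 angelic acid [(Z)-2-methylbut-2-enoic acid]
Product: 21 6β-angelate dithiane [as 18, with O6 esterified by (Z)-2-methylbut-2-enoyl], via mixed anhydride 20 (not isolated)
Conditions: 19, 2,4,6-Cl3C6H2COCl, Et3N, toluene, rt; then 18, toluene, 80 °C
Reagents that add atoms: none
Why: Yamaguchi-type esterification through the mixed anhydride 20. Leaving out DMAP and other nucleophilic catalysts avoids Z-to-E isomerisation to the tiglate, the known weakness of angelate acylations.

Step 15
Reactants: 21 6β-angelate dithiane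
Product: 22 15-aldehyde [C5 bears C4H2–C15H=O; all other groups as in the target]
Conditions: PhI(OCOCF3)2, MeCN/H2O (9:1), 0 °C → rt
Reagents that add atoms: water, O
Why: Oxidative dethioacetalisation with the hypervalent iodine reagent (activation at sulfur, hydrolysis of the thionium ion); it is neutral to the esters and to the electron-poor and unactivated alkenes present.

Step 16
Reactants: 22 15-aldehyde
Product: 23 target compound CNP0228039.1
Conditions: aq. CH2O (37%), pyrrolidine (cat.), EtCO2H (cat.), i-PrOH, 45 °C
Reagents that add atoms: formaldehyde, C=O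
Why: Amine-catalysed α-methylenation of an aldehyde (enamine formation, Mannich-type condensation with formaldehyde, loss of the amine). C4 is the only enolisable aldehyde α-carbon, and the trans-lactone holds C11 equatorial, so the enamine cannot reach the methylene lactone intramolecularly.

## Compound list

1 | (S)-(+)-carvone, (5S)-2-methyl-5-(prop-1-en-2-yl)cyclohex-2-en-1-one | CC1=CC[C@@H](CC1=O)C(C)=C | starting material
2 | linear trimethylsilyl dienol ether, (5R)-2-methyl-5-(prop-1-en-2-yl)-1-(trimethylsilyloxy)cyclohexa-1,3-diene | CC1=C(O[Si](C)(C)C)C[C@@H](C(C)=C)C=C1 | intermediate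
3 | trans γ-hydroxy enone (6α-OH), (4R,5S)-4-hydroxy-2-methyl-5-(prop-1-en-2-yl)cyclohex-2-en-1-one | CC1=C[C@@H](O)[C@H](C(C)=C)CC1=O | intermediate
4 | cis 4-nitrobenzoate (6β-O), 4-nitrobenzoate ester of 5 | CC1=C[C@H](OC(=O)c2ccc(cc2)[N+](=O)[O-])[C@H](C(C)=C)CC1=O | intermediate
5 | cis γ-hydroxy enone (6β-OH), (4S,5S)-4-hydroxy-2-methyl-5-(prop-1-en-2-yl)cyclohex-2-en-1-one | CC1=C[C@H](O)[C@H](C(C)=C)CC1=O | intermediate
6 | ethyl vinyl ether | C=COCC | starting material
7 | iodoacetal, (4S,5S)-4-(1-ethoxy-2-iodoethoxy)-2-methyl-5-(prop-1-en-2-yl)cyclohex-2-en-1-one (C15 epimers) | CC1=C[C@H](OC(CI)OCC)[C@H](C(C)=C)CC1=O | intermediate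
8 | acetaldehyde | CC=O | starting material
9 | diethylboron enolate of the cyclised ketone (C9–O–BEt2, C9=C10; cis-fused 15-ethoxytetrahydrofuran at C5/C6; 7β-isopropenyl) | CC1=C(OB(CC)CC)C[C@@H](C(C)=C)[C@H]2OC(OCC)C[C@@H]12 | intermediate (not isolated)
10 | aldol adduct: C9 ketone, 10β-methyl, 10α-(1-hydroxyethyl), 7β-isopropenyl, 5β,6β-cis-fused 15-ethoxytetrahydrofuran (C1 and C15 epimers) | CC(O)[C@]1(C)C(=O)C[C@@H](C(C)=C)[C@H]2OC(OCC)C[C@@H]12 | intermediate
11 | vinyl ketone: as 10 with 10α-vinyl | C=C[C@]1(C)C(=O)C[C@@H](C(C)=C)[C@H]2OC(OCC)C[C@@H]12 | intermediate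
12 | 8α-hydroxy ketone | C=C[C@]1(C)C(=O)[C@H](O)[C@@H](C(C)=C)[C@H]2OC(OCC)C[C@@H]12 | intermediate
13 | 8α,9α-diol | C=C[C@]1(C)[C@H](O)[C@H](O)[C@@H](C(C)=C)[C@H]2OC(OCC)C[C@@H]12 | intermediate
14 | 8α,9α,12-triol (C7 bears 3-hydroxyprop-1-en-2-yl) | C=C[C@]1(C)[C@H](O)[C@H](O)[C@@H](C(=C)CO)[C@H]2OC(OCC)C[C@@H]12 | intermediate
15 | 8,12-lactol (α-methylene lactol trans-fused at C7/C8, 9α-OH) | C=C[C@]1(C)[C@H](O)[C@@H]2OC(O)C(=C)[C@H]2[C@H]3OC(OCC)C[C@@H]13 | intermediate (not isolated)
16 | 9α-hydroxy 8α,12-lactone (trans-fused α-methylene-γ-butyrolactone, acetal intact) | C=C[C@]1(C)[C@H](O)[C@@H]2OC(=O)C(=C)[C@H]2[C@H]3OC(OCC)C[C@@H]13 | intermediate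
17 | 9α-acetate of 16 | C=C[C@]1(C)[C@H](OC(C)=O)[C@@H]2OC(=O)C(=C)[C@H]2[C@H]3OC(OCC)C[C@@H]13 | intermediate
18 | 6β-hydroxy dithiane (C5 bears CH2–(1,3-dithian-2-yl)) | C=C[C@]1(C)[C@H](OC(C)=O)[C@@H]2OC(=O)C(=C)[C@H]2[C@@H](O)[C@H]1CC3SCCCS3 | intermediate
19 | angelic acid, (Z)-2-methylbut-2-enoic acid | C/C=C(/C)C(=O)O | starting material
20 | angelic 2,4,6-trichlorobenzoic mixed anhydride | C/C=C(/C)C(=O)OC(=O)c1c(Cl)cc(Cl)cc1Cl | intermediate (not isolated)
21 | 6β-angelate dithiane | C=C[C@]1(C)[C@H](OC(C)=O)[C@@H]2OC(=O)C(=C)[C@H]2[C@@H](OC(=O)/C(C)=C\C)[C@H]1CC3SCCCS3 | intermediate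
22 | 15-aldehyde (C5 bears CH2–CHO; 6β-angelate, 9α-acetate, 8α,12-lactone, 10α-vinyl) | C=C[C@]1(C)[C@H](OC(C)=O)[C@@H]2OC(=O)C(=C)[C@H]2[C@@H](OC(=O)/C(C)=C\C)[C@H]1CC=O | intermediate
23 | CNP0228039.1 | C=C[C@]1(C)[C@H](OC(C)=O)[C@@H]2OC(=O)C(=C)[C@H]2[C@@H](OC(=O)/C(C)=C\C)[C@H]1C(=C)C=O | target

## Step count and least certain steps

Total step count: 16. Longest linear sequence: 16 steps (1 → 23); 6, 8 and 19 are purchased and enter in single steps.

**Step 6 (key step).** The likeliest failure is that enolate 9 is protonated, or the C10 radical is reduced, before the hindered tetrasubstituted enolate adds to 8; the adduct may also revert by retro-aldol on work-up, or 8 may be taken up on both faces. Fallback: the two bond formations are separated. From 7, tin hydride cyclisation (Bu3SnH, AIBN, benzene, 80 °C) gives the cyclised ketone F1. Thermodynamic silylation (Me3SiCl, Et3N, DMF, 100 °C) gives the tetrasubstituted silyl enol ether F2. Regiospecific release of the lithium enolate with MeLi (THF, 0 °C) and addition of 8 at −78 °C returns to the route at 10.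

**Step 9.** Hydride may be delivered from the α face (axial attack), because the axial 10β-methyl flanks the equatorial trajectory; the free ketol may also enolise towards the isomeric ketol. Fallback: the other epimer is made on purpose and inverted. From 12, NaBH4/CeCl3·7H2O (MeOH, −78 °C) gives the 9β-epimeric diol F3, which the chemistry of steps 10 and 11 takes through the 9β triol F4 and the 9β lactol F5 (not isolated) to the 9β-hydroxy lactone F6. The equatorial alcohol is converted into the triflate F7 (Tf2O, pyridine) and displaced with CsOAc/18-crown-6 (toluene, 60 °C; Lattrell–Dax-type inversion, with no antiperiplanar hydrogen available for elimination). This gives the acetate directly and returns at 17.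

**Step 10.** The ene reaction may be sluggish or unselective: selenium may be tied up by the cis-diol as a selenite ester, C7–H may be oxidised, or the product may be over-oxidised. Fallback: from 13, ene-type allylic chlorination of the isopropenyl group (Ca(OCl)2, CO2, CH2Cl2/H2O, 0 °C) gives the allylic chloride F8. Amine N-oxide oxidation (Me3NO, DMSO, rt) raises C12 to the aldehyde level, which in ring-closed form is lactol 15, and the MnO2 of step 11 carries this on to 16.

**Step 13.** Thiol may add to the methylene lactone, the exchange may stop at the cyclic monothioacetal, or the liberated O6–H may attack the lactone under the Lewis acid. Fallback: the aldehyde is unveiled through the alcohol level. From 17, aqueous acid (AcOH/H2O/THF, 50 °C) gives the 6,15-lactol F9, and NaBH(OAc)3 (AcOH/MeCN), which spares conjugated esters, reduces its open form to the 6,15-diol F10. The primary hydroxyl is silylated (TBSCl, imidazole) to the silyl ether F11, O6 is acylated under the conditions of step 14 to the angelate silyl ether F12, and HF·pyridine gives the primary alcohol F13. Dess–Martin periodinane oxidation returns at 22.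

**Step 14.** Acylation of the axial O6–H, flanked on both sides, may be slow; prolonged heating with amine invites Z-to-E isomerisation and migration of the lactone acyl group from O8 to O6. Fallback: the Z-alkene is built on the ester. From 18, esterification with 2-[bis(2,2,2-trifluoroethoxy)phosphoryl]propanoic acid (DCC, DMAP cat.) gives the phosphonopropionate F14, and Still–Gennari olefination (KN(SiMe3)2, 18-crown-6, THF, −78 °C, then 8) returns at 21.

## Further compounds

F1 | step 6 | cyclised ketone (C10–H epimers; cis-fused 15-ethoxytetrahydrofuran, 7β-isopropenyl) | CC1C(=O)C[C@@H](C(C)=C)[C@H]2OC(OCC)C[C@@H]12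
F2 | step 6 | tetrasubstituted trimethylsilyl enol ether (C9–OSiMe3, C9=C10) | CC1=C(O[Si](C)(C)C)C[C@@H](C(C)=C)[C@H]2OC(OCC)C[C@@H]12
F3 | step 9 | 9β-epimeric diol (8α,9β) | C=C[C@]1(C)[C@@H](O)[C@H](O)[C@@H](C(C)=C)[C@H]2OC(OCC)C[C@@H]12
F4 | step 9 | 9β triol (8α,9β,12) | C=C[C@]1(C)[C@@H](O)[C@H](O)[C@@H](C(=C)CO)[C@H]2OC(OCC)C[C@@H]12
F5 | step 9 | 9β lactol (not isolated) | C=C[C@]1(C)[C@@H](O)[C@@H]2OC(O)C(=C)[C@H]2[C@H]3OC(OCC)C[C@@H]13
F6 | step 9 | 9β-hydroxy 8α,12-lactone | C=C[C@]1(C)[C@@H](O)[C@@H]2OC(=O)C(=C)[C@H]2[C@H]3OC(OCC)C[C@@H]13
F7 | step 9 | 9β-triflate | C=C[C@]1(C)[C@@H](OS(=O)(=O)C(F)(F)F)[C@@H]2OC(=O)C(=C)[C@H]2[C@H]3OC(OCC)C[C@@H]13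
F8 | step 10 | allylic chloride (C7 bears 3-chloroprop-1-en-2-yl; 8α,9α-diol) | C=C[C@]1(C)[C@H](O)[C@H](O)[C@@H](C(=C)CCl)[C@H]2OC(OCC)C[C@@H]12
F9 | step 13 | 6,15-lactol | C=C[C@]1(C)[C@H](OC(C)=O)[C@@H]2OC(=O)C(=C)[C@H]2[C@H]3OC(O)C[C@@H]13
F10 | step 13 | 6,15-diol | C=C[C@]1(C)[C@H](OC(C)=O)[C@@H]2OC(=O)C(=C)[C@H]2[C@@H](O)[C@H]1CCO
F11 | step 13 | 15-O-tert-butyldimethylsilyl ether | C=C[C@]1(C)[C@H](OC(C)=O)[C@@H]2OC(=O)C(=C)[C@H]2[C@@H](O)[C@H]1CCO[Si](C)(C)C(C)(C)C
F12 | step 13 | 6β-angelate 15-silyl ether | C=C[C@]1(C)[C@H](OC(C)=O)[C@@H]2OC(=O)C(=C)[C@H]2[C@@H](OC(=O)/C(C)=C\C)[C@H]1CCO[Si](C)(C)C(C)(C)C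
F13 | step 13 | 6β-angelate 15-alcohol | C=C[C@]1(C)[C@H](OC(C)=O)[C@@H]2OC(=O)C(=C)[C@H]2[C@@H](OC(=O)/C(C)=C\C)[C@H]1CCO
F14 | step 14 | O6 2-[bis(2,2,2-trifluoroethoxy)phosphoryl]propanoate of 18 | C=C[C@]1(C)[C@H](OC(C)=O)[C@@H]2OC(=O)C(=C)[C@H]2[C@@H](OC(=O)C(C)P(=O)(OCC(F)(F)F)OCC(F)(F)F)[C@H]1CC3SCCCS3
A1 | alternative 1 | acyclic C9 aldehyde with (E)-allylsilane at C10 | O=C[C@H](O[Si](C)(C)C(C)(C)C)[C@@H](C(=C)C(=O)OC)[C@@H](OC(=O)/C(C)=C\C)[C@@H](C(=C)CO[Si](C)(C)C(C)(C)C)/C(C)=C/C[Si](C)(C)C
A2 | alternative 1 | cyclohexan-9-ol with methyl and vinyl on C10 | C=C[C@]1(C)[C@H](O)[C@H](O[Si](C)(C)C(C)(C)C)[C@@H](C(=C)C(=O)OC)[C@@H](OC(=O)/C(C)=C\C)[C@H]1C(=C)CO[Si](C)(C)C(C)(C)C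
A3 | alternative 2 | acyclic C6 aldehyde with 2-(bromomethyl)enoate | O=C[C@H](C(=C)COCc1ccc(OC)cc1)[C@H]1OC(C)(C)O[C@H]1[C@@](C)(C=C)/C=C(\CBr)C(=O)OC
A4 | alternative 2 | cyclohexane with cis-fused O6–C15 methylene lactone | C=C[C@]1(C)[C@@H]2OC(C)(C)O[C@@H]2[C@@H](C(=C)COCc2ccc(OC)cc2)[C@H]3OC(=O)C(=C)[C@@H]13
A5 | alternative 3 | O8 diazophosphonoacetate with C7H2 | C=C[C@]1(C)[C@H](OC(C)=O)[C@H](OC(=O)C(=[N+]=[N-])P(=O)(OCC)OCC)C[C@@H](OC(=O)/C(C)=C\C)[C@H]1C(=C)CO[Si](C)(C)C(C)(C)C
A6 | alternative 3 | trans-fused α-phosphono γ-lactone | C=C[C@]1(C)[C@H](OC(C)=O)[C@@H]2OC(=O)[C@@H](P(=O)(OCC)OCC)[C@H]2[C@@H](OC(=O)/C(C)=C\C)[C@H]1C(=C)CO[Si](C)(C)C(C)(C)C
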